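**Retrosynthetic overview**
- Target ⇐ hexabenzyl ether ⇐ enantioselective rhodium-catalysed aryl addition to the chromone half of a chromone–flavone biaryl (sets C2 last), then global hydrogenolysis.
- Chromone–flavone ⇐ one-pot twofold intramolecular Friedel–Crafts acylation: both pyranone rings are closed at C4–C4a from a bis(aryloxypropenoic acid); the positions of the two tether oxygens fix the 6- and 8-attachment of the biaryl bond.
- Diacid ⇐ two oxa-Michael additions of an unsymmetrical 2,4'-biphenol: ethyl propiolate at the para phenol, an aryl propiolate at the ortho phenol.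
- Biphenol ⇐ MOM-directed aryllithium + 2,6-bis(benzyloxy)benzoquinone, then quinol reduction; both halves come from 3,5-bis(benzyloxy)phenol.
- Ring order: the two A rings are bought, the two C (pyranone) rings form together, the B rings arrive with the aryl propiolate and the arylboronic acid.

Assumption: the SMILES fixes only C2 (S) and leaves the hindered biaryl axis undefined, so the 2S compound is the target irrespective of the axis; 3,5-bis(benzyloxy)phenol is taken as a catalogue chemical.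

Step 1
Reactants: 1 3,5-bis(benzyloxy)phenol
Product: 2 2,6-bis(benzyloxy)-1,4-benzoquinone
Conditions: K2NO(SO3)2 (2.5 equiv), KH2PO4, acetone/H2O, 0 °C to rt
Reagents that add atoms: dipotassium nitrosodisulfonate, [K+].[K+].[O]N(S(=O)(=O)[O-])S(=O)(=O)[O-]
Why: Teuber oxidation of an electron-rich phenol with a free para position gives the para-quinone cleanly (as with 3,5-dimethoxyphenol), and the new carbonyl lies between the two benzyloxy-bearing carbons.

Step 2
Reactants: 1 3,5-bis(benzyloxy)phenol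
Product: 3 1,3-bis(benzyloxy)-5-(methoxymethoxy)benzene
Conditions: MOMCl, iPr2NEt, CH2Cl2, 0 °C to rt
Reagents that add atoms: chloromethyl methyl ether, COCCl
Why: Williamson-type O-alkylation of the phenol (MOM protection) installs the group that directs the ortho-lithiation of the next step.

Step 3
Reactants: 3 1,3-bis(benzyloxy)-5-(methoxymethoxy)benzene; 2 2,6-bis(benzyloxy)-1,4-benzoquinone
Product: 6 2,2',4',6-tetrakis(benzyloxy)-6'-(methoxymethoxy)-[1,1'-biphenyl]-4-ol, via aryllithium 4 (not isolated), via para-quinol 5 (not isolated)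
Conditions: n-BuLi, THF, 0 °C; then 2, −78 °C; then AcOH, Zn dust, −78 °C to rt
Reagents that add atoms: none
Why: Directed ortho-metalation puts lithium between the OCH2OMe group and a benzyloxy group, the aryllithium adds 1,2 to the quinone carbonyl flanked by the two enol-ether carbons (the other carbonyl is a deactivated doubly vinylogous ester), and zinc in acetic acid reductively aromatises the para-quinol (quinol-to-phenol reduction), so the aryl–aryl bond ends up para to the free phenol on one ring and ortho to the protected phenol on the other.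

Step 4
Reactants: 6 2,2',4',6-tetrakis(benzyloxy)-6'-(methoxymethoxy)-[1,1'-biphenyl]-4-ol; 7 ethyl propiolate
Product: 9 ethyl (2E)-3-{[2,2',4',6-tetrakis(benzyloxy)-6'-hydroxy-[1,1'-biphenyl]-4-yl]oxy}prop-2-enoate, via MOM-protected acrylate 8 (not isolated)
Conditions: DABCO (10 mol%), CH2Cl2, 0 °C to rt; then HCl (4 M in dioxane), 0 °C to rt
Reagents that add atoms: none
Why: DABCO-catalysed oxa-Michael addition of the only free phenol to ethyl propiolate gives the (E)-3-aryloxyacrylate, and anhydrous HCl then cleaves the MOM acetal without touching the benzyl ethers or the push–pull enol ether.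

Step 5
Reactants: 10 1-(benzyloxy)-4-iodobenzene; 7 ethyl propiolate
Product: 11 ethyl 3-[4-(benzyloxy)phenyl]prop-2-ynoate
Conditions: PdCl2(PPh3)2 (2 mol%), CuI (4 mol%), K2CO3, THF, 60 °C
Reagents that add atoms: none
Why: Sonogashira coupling of an aryl iodide with ethyl propiolate, run with carbonate instead of an amine so that nothing adds to the propiolate.

Step 6
Reactants: 9 ethyl (2E)-3-{[2,2',4',6-tetrakis(benzyloxy)-6'-hydroxy-[1,1'-biphenyl]-4-yl]oxy}prop-2-enoate; 11 ethyl 3-[4-(benzyloxy)phenyl]prop-2-ynoate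
Product: 13 (2E)-3-{[2,2',4',6-tetrakis(benzyloxy)-6'-({(1Z)-1-[4-(benzyloxy)phenyl]-2-carboxyethenyl}oxy)-[1,1'-biphenyl]-4-yl]oxy}prop-2-enoic acid, via diester 12 (not isolated)
Conditions: Cs2CO3 (20 mol%), DMF, 60 °C; then LiOH, THF/H2O, rt; 1 M HCl work-up
Reagents that add atoms: lithium hydroxide, [Li+].[OH-]
Why: Base-catalysed oxa-Michael addition (hydrophenoxylation) of the remaining hindered phenol to the aryl propiolate gives the 3-aryloxycinnamate (anti addition, Z major, geometry irrelevant later), and LiOH saponification of both esters follows the classical preparation of 3-aryloxyacrylic and 3-aryloxycinnamic acids.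

Step 7
Reactants: 13 (2E)-3-{[2,2',4',6-tetrakis(benzyloxy)-6'-({(1Z)-1-[4-(benzyloxy)phenyl]-2-carboxyethenyl}oxy)-[1,1'-biphenyl]-4-yl]oxy}prop-2-enoic acid
Product: 15 5,7-bis(benzyloxy)-8-[5,7-bis(benzyloxy)-4-oxo-4H-chromen-6-yl]-2-[4-(benzyloxy)phenyl]-4H-chromen-4-one, via bis(acid chloride) 14 (not isolated)
Conditions: 1-chloro-N,N,2-trimethylprop-1-en-1-amine (2.4 equiv), CH2Cl2, 0 °C to rt; then (CF3)2CHOH, rt
Reagents that add atoms: none
Why: Twofold intramolecular Friedel–Crafts acylation (chromone closure of a 3-aryloxyacrylic acid plus Ruhemann-type flavone closure of a 3-aryloxycinnamic acid) on the neutrally formed bis(acid chloride) in ionising hexafluoroisopropanol, where each acylium can reach only the carbon ortho to its own tether oxygen (one of two equivalent positions on the para-tethered ring, the single free position on the ortho-tethered ring), so both pyranone rings form with the required 6,8''-connectivity while the E arm isomerises through its oxocarbenium–ketene resonance form.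

Step 8
Reactants: 15 5,7-bis(benzyloxy)-8-[5,7-bis(benzyloxy)-4-oxo-4H-chromen-6-yl]-2-[4-(benzyloxy)phenyl]-4H-chromen-4-one; 16 [4-(benzyloxy)phenyl]boronic acid
Product: 17 (2S)-5,7-bis(benzyloxy)-6-{5,7-bis(benzyloxy)-2-[4-(benzyloxy)phenyl]-4-oxo-4H-chromen-8-yl}-2-[4-(benzyloxy)phenyl]-2,3-dihydro-4H-chromen-4-one
Conditions: [Rh(OH)(C8H12)]2 (3 mol%; C8H12 = cycloocta-1,5-diene), (S)-MeO-F12-BIPHEP (6.6 mol%), 16 (4 equiv), toluene/H2O, 50 °C
Reagents that add atoms: none
Why: Rhodium-catalysed asymmetric 1,4-addition of the arylboronic acid (Hayashi–Miyaura reaction) occurs only at the 2-unsubstituted chromone (the 2-aryl flavone is inert), the (S)-configured electron-poor bisphosphine delivering the aryl group to the face that gives 2S (same sense as (S)-BINAP additions to cyclic enones) under base-free conditions that do not open the flavanone ring.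

Step 9
Reactants: 17 (2S)-5,7-bis(benzyloxy)-6-{5,7-bis(benzyloxy)-2-[4-(benzyloxy)phenyl]-4-oxo-4H-chromen-8-yl}-2-[4-(benzyloxy)phenyl]-2,3-dihydro-4H-chromen-4-one
Product: 18 (2S)-6-[5,7-dihydroxy-2-(4-hydroxyphenyl)-4-oxo-4H-chromen-8-yl]-5,7-dihydroxy-2-(4-hydroxyphenyl)-2,3-dihydro-4H-chromen-4-one (target)
Conditions: H2 (1 atm), 10% Pd/C, EtOAc/MeOH, rt
Reagents that add atoms: none
Why: Hydrogenolysis of the six benzyl ethers under neutral conditions, which at one atmosphere leaves the flavone double bond intact and, having neither base nor strong acid, cannot epimerise C2.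

**Compound list**
1 | 3,5-bis(benzyloxy)phenol | Oc1cc(OCc2ccccc2)cc(OCc2ccccc2)c1 | starting material
2 | 2,6-bis(benzyloxy)-1,4-benzoquinone | O=C1C=C(OCc2ccccc2)C(=O)C(OCc2ccccc2)=C1 | intermediate
3 | 1,3-bis(benzyloxy)-5-(methoxymethoxy)benzene | COCOc1cc(OCc2ccccc2)cc(OCc2ccccc2)c1 | intermediate
4 | [2,4-bis(benzyloxy)-6-(methoxymethoxy)phenyl]lithium | [Li]c1c(OCOC)cc(OCc2ccccc2)cc1OCc1ccccc1 | intermediate
5 | 3,5-bis(benzyloxy)-4-[2,4-bis(benzyloxy)-6-(methoxymethoxy)phenyl]-4-hydroxycyclohexa-2,5-dien-1-one | O=C1C=C(OCc2ccccc2)C(O)(c2c(OCOC)cc(OCc3ccccc3)cc2OCc2ccccc2)C(OCc2ccccc2)=C1 | intermediate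
6 | 2,2',4',6-tetrakis(benzyloxy)-6'-(methoxymethoxy)-[1,1'-biphenyl]-4-ol | Oc1cc(OCc2ccccc2)c(-c2c(OCOC)cc(OCc3ccccc3)cc2OCc2ccccc2)c(OCc2ccccc2)c1 | intermediate
7 | ethyl propiolate (ethyl prop-2-ynoate) | C#CC(=O)OCC | starting material
8 | ethyl (2E)-3-{[2,2',4',6-tetrakis(benzyloxy)-6'-(methoxymethoxy)-[1,1'-biphenyl]-4-yl]oxy}prop-2-enoate | CCOC(=O)/C=C/Oc1cc(OCc2ccccc2)c(-c2c(OCOC)cc(OCc3ccccc3)cc2OCc2ccccc2)c(OCc2ccccc2)c1 | intermediate
9 | ethyl (2E)-3-{[2,2',4',6-tetrakis(benzyloxy)-6'-hydroxy-[1,1'-biphenyl]-4-yl]oxy}prop-2-enoate | CCOC(=O)/C=C/Oc1cc(OCc2ccccc2)c(-c2c(O)cc(OCc3ccccc3)cc2OCc2ccccc2)c(OCc2ccccc2)c1 | intermediate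
10 | 1-(benzyloxy)-4-iodobenzene | Ic1ccc(OCc2ccccc2)cc1 | starting material
11 | ethyl 3-[4-(benzyloxy)phenyl]prop-2-ynoate | CCOC(=O)C#Cc1ccc(OCc2ccccc2)cc1 | intermediate
12 | ethyl (2E)-3-{[2,2',4',6-tetrakis(benzyloxy)-6'-({(1Z)-1-[4-(benzyloxy)phenyl]-3-ethoxy-3-oxoprop-1-en-1-yl}oxy)-[1,1'-biphenyl]-4-yl]oxy}prop-2-enoate (Z cinnamate shown; the E isomer cyclises equally) | CCOC(=O)/C=C/Oc1cc(OCc2ccccc2)c(-c2c(O/C(=C\C(=O)OCC)c3ccc(OCc4ccccc4)cc3)cc(OCc3ccccc3)cc2OCc2ccccc2)c(OCc2ccccc2)c1 | intermediate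
13 | (2E)-3-{[2,2',4',6-tetrakis(benzyloxy)-6'-({(1Z)-1-[4-(benzyloxy)phenyl]-2-carboxyethenyl}oxy)-[1,1'-biphenyl]-4-yl]oxy}prop-2-enoic acid | OC(=O)/C=C/Oc1cc(OCc2ccccc2)c(-c2c(O/C(=C\C(=O)O)c3ccc(OCc4ccccc4)cc3)cc(OCc3ccccc3)cc2OCc2ccccc2)c(OCc2ccccc2)c1 | intermediate
14 | (2E)-3-{[2,2',4',6-tetrakis(benzyloxy)-6'-({(1Z)-1-[4-(benzyloxy)phenyl]-3-chloro-3-oxoprop-1-en-1-yl}oxy)-[1,1'-biphenyl]-4-yl]oxy}prop-2-enoyl chloride | ClC(=O)/C=C/Oc1cc(OCc2ccccc2)c(-c2c(O/C(=C\C(=O)Cl)c3ccc(OCc4ccccc4)cc3)cc(OCc3ccccc3)cc2OCc2ccccc2)c(OCc2ccccc2)c1 | intermediate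
15 | 5,7-bis(benzyloxy)-8-[5,7-bis(benzyloxy)-4-oxo-4H-chromen-6-yl]-2-[4-(benzyloxy)phenyl]-4H-chromen-4-one | O=c1ccoc2cc(OCc3ccccc3)c(-c3c(OCc4ccccc4)cc(OCc4ccccc4)c4c(=O)cc(-c5ccc(OCc6ccccc6)cc5)oc34)c(OCc3ccccc3)c12 | intermediate
16 | [4-(benzyloxy)phenyl]boronic acid | OB(O)c1ccc(OCc2ccccc2)cc1 | starting material
17 | (2S)-5,7-bis(benzyloxy)-6-{5,7-bis(benzyloxy)-2-[4-(benzyloxy)phenyl]-4-oxo-4H-chromen-8-yl}-2-[4-(benzyloxy)phenyl]-2,3-dihydro-4H-chromen-4-one | O=C1C[C@@H](c2ccc(OCc3ccccc3)cc2)Oc2cc(OCc3ccccc3)c(-c3c(OCc4ccccc4)cc(OCc4ccccc4)c4c(=O)cc(-c5ccc(OCc6ccccc6)cc5)oc34)c(OCc3ccccc3)c21 | intermediate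
18 | (2S)-6-[5,7-dihydroxy-2-(4-hydroxyphenyl)-4-oxo-4H-chromen-8-yl]-5,7-dihydroxy-2-(4-hydroxyphenyl)-2,3-dihydro-4H-chromen-4-one | O=C1C[C@@H](c2ccc(O)cc2)Oc2cc(O)c(-c3c(O)cc(O)c4c(=O)cc(-c5ccc(O)cc5)oc34)c(O)c21 | target

**Totals**
Total step count: 9.
Longest linear sequence: 7 steps (steps 2, 3, 4, 6, 7, 8, 9, from 1 to 18); steps 1 and 5 are side branches.

**Three steps most likely to fail**

Step 3. The hindered aryllithium may transfer an electron to the quinone instead of adding to its carbonyl, and the lithiation must be selective for the position next to the MOM group. Fallback, setting out from 1 and 3 and coming back at 6: the aryl–aryl bond is made by cross-coupling instead of carbonyl addition and reduction. Compound 1 is brominated para to the hydroxyl (NBS, CH2Cl2, −78 °C, minor ortho isomer removed) to give 4-bromo-3,5-bis(benzyloxy)phenol F1. The lithio species from 3 is quenched with B(OMe)3 and hydrolysed to [2,4-bis(benzyloxy)-6-(methoxymethoxy)phenyl]boronic acid F2. Suzuki–Miyaura coupling of F1 with F2 (Pd(OAc)2, SPhos, K3PO4, toluene/H2O, 90 °C) then gives 6.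

Step 7. The vinylogous acid chlorides may ionise too sluggishly for the flavone closure, or HCl in hexafluoroisopropanol may attack benzyl ethers. Fallback, setting out from 13 and coming back at 15: the electrophile is changed from an acylium ion to an activated amide. Compound 13 is converted (EDC, HOBt, Me2NH) into the bis(N,N-dimethylamide) F3. Activation with Tf2O and 2-chloropyridine (CH2Cl2, −78 to 0 °C) brings about a twofold intramolecular Vilsmeier–Haack-type ring closure, and aqueous NaHCO3 hydrolysis of the two iminium salts gives 15.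

Step 8. The electron-rich chromone with a bulky 6-aryl group may react slowly or with low ee, the two atropisomers of 15 may behave differently, and the sense of induction rests on analogy. Fallback, setting out from 15 and coming back at 17: catalytic enantiocontrol is replaced by resolution. Achiral conjugate addition of 16 to 15 (Pd(OCOCF3)2, 2,2'-bipyridine, AcOH/THF/H2O, 60 °C) gives the racemic hexabenzyl ether F4. Preparative HPLC on an amylose-carbamate chiral stationary phase gives 17, and the unwanted 2R antipode is returned to F4 by DBU-induced ring opening and re-closure.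

**Further compounds**
F1 | step 3 | 4-bromo-3,5-bis(benzyloxy)phenol | Oc1cc(OCc2ccccc2)c(Br)c(OCc2ccccc2)c1
F2 | step 3 | [2,4-bis(benzyloxy)-6-(methoxymethoxy)phenyl]boronic acid | OB(O)c1c(OCOC)cc(OCc2ccccc2)cc1OCc1ccccc1
F3 | step 7 | (2E)-3-{[2,2',4',6-tetrakis(benzyloxy)-6'-({(1Z)-1-[4-(benzyloxy)phenyl]-3-(dimethylamino)-3-oxoprop-1-en-1-yl}oxy)-[1,1'-biphenyl]-4-yl]oxy}-N,N-dimethylprop-2-enamide | CN(C)C(=O)/C=C/Oc1cc(OCc2ccccc2)c(-c2c(O/C(=C\C(=O)N(C)C)c3ccc(OCc4ccccc4)cc3)cc(OCc3ccccc3)cc2OCc2ccccc2)c(OCc2ccccc2)c1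
F4 | step 8 | racemic 5,7-bis(benzyloxy)-6-{5,7-bis(benzyloxy)-2-[4-(benzyloxy)phenyl]-4-oxo-4H-chromen-8-yl}-2-[4-(benzyloxy)phenyl]-2,3-dihydro-4H-chromen-4-one | O=C1CC(c2ccc(OCc3ccccc3)cc2)Oc2cc(OCc3ccccc3)c(-c3c(OCc4ccccc4)cc(OCc4ccccc4)c4c(=O)cc(-c5ccc(OCc6ccccc6)cc5)oc34)c(OCc3ccccc3)c21
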